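**Retrosynthetic overview**

- The target is a (2S)-flavanone. Ring C is disconnected at two bonds at once: C3–C4 (methylene to ketone carbon) and O1–C2 (ring oxygen to the benzylic stereocentre). This leads to 2,3-dihydroxy-4,5,6-trimethoxybenzaldehyde (ring A, C4 as CHO) and 4-ethynyl-1,2-dimethoxybenzene (ring B, C2–C3 as an alkyne, so the annulation is redox-neutral and loses no atom).
- Both bonds form in one flask. Rhodium-catalysed hydroacylation of the alkyne by the aldehyde makes C3–C4 and an open 2'-hydroxychalcone. A chalcone isomerase then makes O1–C2 and sets C2 as S, a closure that no small-molecule catalyst performs with high selectivity on an unactivated 2'-hydroxychalcone.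
- Enabling feature: the free phenolic oxygen O1 on C8a of ring A, ortho to the carbonyl carbon C4. It first anchors rhodium beside the formyl C–H bond and then is the nucleophile that closes ring C. The neighbouring 8-OH cannot reach C2 through a six-membered ring, and the 5-OMe group favours the closed form, so no protecting group is needed.
- The aldehyde comes from 3,4,5-trimethoxyphenol in three steps: ortho-formylation, Dakin oxidation to the catechol, and a second ortho-formylation at the only free ring carbon.
- Order of rings: A and B are bought as benzenes, ring A is fully oxygenated first, ring C is closed last in the key step.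

Key step: step 4

Assumption: a chalcone isomerase that accepts the 6'-O-methylated, fully substituted ring A of the chalcone (a wild-type enzyme from a small panel or a variant with a widened ring A pocket) is taken to be at hand; the 2S sense of this enzyme class is the property the route relies on.

**Route**

Step 1
Reactants: 1 3,4,5-trimethoxyphenol
Product: 2 6-hydroxy-2,3,4-trimethoxybenzaldehyde
Conditions: MgCl2, Et3N, (CH2O)n, MeCN, reflux; then aq. HCl
Reagents that add atoms: paraformaldehyde (formaldehyde units), C=O
Why: Casnati–Skattebøl ortho-formylation: the magnesium phenoxide of 1 delivers formaldehyde to the carbon next to the hydroxyl and a second formaldehyde takes the hydride of the resulting benzylic alkoxide, and because the two ortho carbons of 1 are equivalent only one aldehyde can form.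

Step 2
Reactants: 2 6-hydroxy-2,3,4-trimethoxybenzaldehyde
Product: 4 3,4,5-trimethoxybenzene-1,2-diol, via aryl formate 3 (not isolated)
Conditions: 30% aq. H2O2, H3BO3, cat. H2SO4, THF, rt, N2; then aq. Na2SO3
Reagents that add atoms: hydrogen peroxide, OO
Why: Dakin oxidation: the hydroperoxide adduct of the electron-rich ortho-hydroxy aldehyde undergoes aryl migration to formate 3, which is hydrolysed in the acidic aqueous medium, while boric acid holds the new catechol as a borate ester and so shields it from further oxidation.

Step 3
Reactants: 4 3,4,5-trimethoxybenzene-1,2-diol
Product: 5 2,3-dihydroxy-4,5,6-trimethoxybenzaldehyde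
Conditions: MgCl2, Et3N, (CH2O)n, MeCN, reflux, Ar; then aq. HCl
Reagents that add atoms: paraformaldehyde (formaldehyde units), C=O
Why: The same magnesium-mediated ortho-formylation (Casnati–Skattebøl) now meets a ring with a single free carbon, which lies ortho to a hydroxyl, so the regiochemistry cannot go astray and 5 carries the hydroxy aldehyde pair that the key step needs.

Step 4
Reactants: 5 2,3-dihydroxy-4,5,6-trimethoxybenzaldehyde; 6 4-ethynyl-1,2-dimethoxybenzene
Product: 8 (2S)-2-(3,4-dimethoxyphenyl)-8-hydroxy-5,6,7-trimethoxy-2,3-dihydro-4H-chromen-4-one, via chalcone 7 (not isolated)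
Conditions: [RhCl(cod)]2 (2.5 mol %), dppf (1,1'-bis(diphenylphosphino)ferrocene, Fe(C5H4PPh2)2, 5 mol %), Na2CO3 (5 mol %), toluene, 80 °C, Ar, slow addition of 6; then toluene removed in the same flask, DMSO/potassium phosphate buffer (KH2PO4/K2HPO4, pH 6.8) 1:9, chalcone isomerase (chalcone–flavanone isomerase, EC 5.5.1.6), 30 °C, Ar
Reagents that add atoms: none
Why: The deprotonated 2-hydroxyl of 5 binds monovalent rhodium and steers oxidative addition of the formyl C–H bond to a five-membered acyl(hydrido) aryloxide chelate of trivalent rhodium; syn hydrometalation of 6 (hydride to the aryl-bearing carbon) and C–C reductive elimination should then give the linear (E)-chalcone 7 with the new bond between the carbonyl carbon and the α-carbon (later C4–C3). In the second stage chalcone isomerase binds 7 in its s-trans form, stabilises the 2'-phenoxide and the developing enolate through its polar active-site network, and delivers the phenoxide oxygen to the β-carbon, so that ring C closes by a 6-endo-trig oxa-Michael addition (new O1–C2 bond) before the enolate is protonated at C3. The closest known reaction types are the rhodium-catalysed tandem hydroacylation/oxa-Michael annulation of salicylaldehydes with alkynes and the chalcone isomerase step of flavonoid biosynthesis, which is here asked to accept a non-natural, fully substituted ring A. The single stereocentre C2 is set by the enzyme alone (catalyst control): its active site exposes one face of the enone and this enzyme class gives the 2S flavanone, the configuration of the target. The step needs linear regioselectivity in the hydroacylation, which the aryl group of the terminal alkyne should secure by sending the acyl group to the unsubstituted carbon, and it needs 7 to stay open until the enzyme acts, which the hydrogen bond from the 2'-hydroxyl to the carbonyl in apolar, nearly base-free toluene and the slightly acidic buffer (little free phenoxide, slow racemic background) should secure. Only the hydroxyl ortho to the carbonyl can reach the β-carbon through a six-membered transition state, so the adjacent hydroxyl (the future 8-OH) needs no protection, and the 6'-methoxy group twists the aryl ketone out of conjugation and thereby makes the closed flavanone the thermodynamic sink.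

**Compound list**

1 | 3,4,5-trimethoxyphenol | COc1cc(O)cc(OC)c1OC | starting material
2 | 6-hydroxy-2,3,4-trimethoxybenzaldehyde | O=Cc1c(O)cc(OC)c(OC)c1OC | intermediate
3 | 6-hydroxy-2,3,4-trimethoxyphenyl formate (not isolated) | O=COc1c(O)cc(OC)c(OC)c1OC | intermediate
4 | 3,4,5-trimethoxybenzene-1,2-diol | Oc1cc(OC)c(OC)c(OC)c1O | intermediate
5 | 2,3-dihydroxy-4,5,6-trimethoxybenzaldehyde | O=Cc1c(O)c(O)c(OC)c(OC)c1OC | intermediate
6 | 4-ethynyl-1,2-dimethoxybenzene | C#Cc1ccc(OC)c(OC)c1 | starting material
7 | (2E)-1-(2,3-dihydroxy-4,5,6-trimethoxyphenyl)-3-(3,4-dimethoxyphenyl)prop-2-en-1-one (not isolated) | COc1ccc(/C=C/C(=O)c2c(O)c(O)c(OC)c(OC)c2OC)cc1OC | intermediate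
8 | (2S)-2-(3,4-dimethoxyphenyl)-8-hydroxy-5,6,7-trimethoxy-2,3-dihydro-4H-chromen-4-one | COc1ccc([C@@H]2CC(=O)c3c(c(O)c(OC)c(OC)c3OC)O2)cc1OC | target

**Step count**

Total steps: 4. Longest linear sequence: 4 steps (1 → 2 → 4 → 5 → 8); alkyne 6 enters in step 4.

**Steps most likely to fail**

1. Step 4. Three processes may go wrong.
 - The acyl rhodium hydride may lose CO, or rhodium may be held by the two adjacent ring A oxygens, before the alkyne inserts.
 - The terminal alkyne may oligomerise.
 - The enzyme may turn over the crowded chalcone too slowly, so that racemic background closure erodes the enantiopurity.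

 The fallback sets out from 5 and comes back at 8; it closes the ring on an ester-activated enone with a small chiral catalyst. Roskamp homologation of 5 with tert-butyl diazoacetate (cat. SnCl2, CH2Cl2) should give tert-butyl 3-(2,3-dihydroxy-4,5,6-trimethoxyphenyl)-3-oxopropanoate F1. Knoevenagel condensation with 3,4-dimethoxybenzaldehyde (piperidinium acetate, toluene, molecular sieves) should give tert-butyl 2-(2,3-dihydroxy-4,5,6-trimethoxybenzoyl)-3-(3,4-dimethoxyphenyl)prop-2-enoate F2. A cinchona-derived bifunctional thiourea (the pseudoenantiomer that leads to the 2S series; toluene, −25 °C) should close it by enantioselective oxa-Michael addition to tert-butyl (2S,3R)-2-(3,4-dimethoxyphenyl)-8-hydroxy-5,6,7-trimethoxy-4-oxochromane-3-carboxylate F3. TsOH in toluene at 80 °C should then remove the tert-butyl ester and the carboxyl group to give 8.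

2. Step 3. Both catechol oxygens may chelate magnesium so that formaldehyde is not delivered to the ring carbon, formaldehyde may bridge the two hydroxyls, or the catecholate may be oxidised by traces of air under the basic conditions.

 The fallback sets out from 4 and comes back at 5; it replaces electrophilic formylation by directed metalation. Protection with chloromethyl methyl ether and iPr2NEt in CH2Cl2 should give 1,2,3-trimethoxy-4,5-bis(methoxymethoxy)benzene F4. Lithiation of the only ring C–H, which is flanked by two directing oxygens (n-BuLi, TMEDA, THF, −20 °C), and a DMF quench should give 4,5,6-trimethoxy-2,3-bis(methoxymethoxy)benzaldehyde F5. HCl in MeOH at 40 °C should release 5.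

3. Step 2. The very electron-rich catechol may be oxidised further by the peroxide to quinones faster than the aldehyde is consumed.

 The fallback sets out from 1 and comes back at 4; it installs the second oxygen directly, without the formyl group. Ortho-oxygenation of 1 with 2-iodoxybenzoic acid (IBX, DMF, rt) should give 3,4,5-trimethoxycyclohexa-3,5-diene-1,2-dione F6, which is reduced in the same flask with aqueous Na2S2O4 to 4.

**Further compounds**

F1 | step 4 | tert-butyl 3-(2,3-dihydroxy-4,5,6-trimethoxyphenyl)-3-oxopropanoate | CC(C)(C)OC(=O)CC(=O)c1c(O)c(O)c(OC)c(OC)c1OC
F2 | step 4 | tert-butyl 2-(2,3-dihydroxy-4,5,6-trimethoxybenzoyl)-3-(3,4-dimethoxyphenyl)prop-2-enoate (alkene geometry not controlled) | COc1ccc(C=C(C(=O)OC(C)(C)C)C(=O)c2c(O)c(O)c(OC)c(OC)c2OC)cc1OC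
F3 | step 4 | tert-butyl (2S,3R)-2-(3,4-dimethoxyphenyl)-8-hydroxy-5,6,7-trimethoxy-4-oxochromane-3-carboxylate | COc1ccc([C@@H]2[C@@H](C(=O)OC(C)(C)C)C(=O)c3c(c(O)c(OC)c(OC)c3OC)O2)cc1OC
F4 | step 3 | 1,2,3-trimethoxy-4,5-bis(methoxymethoxy)benzene | COCOc1cc(OC)c(OC)c(OC)c1OCOC
F5 | step 3 | 4,5,6-trimethoxy-2,3-bis(methoxymethoxy)benzaldehyde | COCOc1c(C=O)c(OC)c(OC)c(OC)c1OCOC
F6 | step 2 | 3,4,5-trimethoxycyclohexa-3,5-diene-1,2-dione | O=C1C=C(OC)C(OC)=C(OC)C1=O
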